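**Plan**
Locants: C1 = benzylic CH2, C2 = ketone carbon, C3–C17 = pentadecyl chain. The retrosynthesis first removes two O-benzyl helper groups from the phenols. It then cuts both C–C bonds at C2 together: C2–C3 (acyl–pentadecyl, the bond that joins the two large fragments) and C1–C2 (benzyl–acyl).
This leaves a 3,5-dioxygenated benzyl bromide, carbon monoxide and a primary C15 alkylborane, which itself comes from 1-pentadecene.
Enabling feature: C2 is a single carbonyl carbon. On one side is the benzylic C1 on the resorcinol ring, whose Pd–benzyl species has no β-hydrogen and inserts CO quickly. On the other side is the unbranched primary C3, which is the terminal alkene carbon after anti-Markovnikov hydroboration.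
Forward order: the benzene ring is bought intact and no ring is built. The alcohol is converted to the bromide, a one-flask hydroboration/carbonylative coupling forms C1–C2 and then C2–C3, and hydrogenolysis frees both phenols.
Stereochemistry: the target is achiral, with no stereocentre and no C=C bond, so nothing has to be set.

Key step: step 2

**Step 1**
Reactants: 1 3,5-bis(benzyloxy)benzyl alcohol
Product: 2 3,5-bis(benzyloxy)benzyl bromide
Conditions: CBr4 (1.25 equiv), PPh3 (1.25 equiv), THF, 0 °C → rt
Reagents that add atoms: carbon tetrabromide, BrC(Br)(Br)Br
Why: In this Appel reaction the alcohol is activated as an alkoxyphosphonium salt and displaced by bromide in an SN2 step at the primary benzylic carbon, under neutral conditions that leave the aryl benzyl ethers untouched.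

**Step 2**
Reactants: 3 1-pentadecene; 4 9-borabicyclo[3.3.1]nonane (9-BBN-H); 2 3,5-bis(benzyloxy)benzyl bromide
Product: 7 1-[3,5-bis(benzyloxy)phenyl]heptadecan-2-one, via B-pentadecyl-9-BBN 5 (not isolated), via arylacetylpalladium bromide 6 (not isolated)
Conditions: (i) 3 (1.4 equiv), 4 (0.5 M in THF, 1.3 equiv), 0 °C → rt; (ii) 2 (1.0 equiv), Pd(PPh3)4 (5 mol %), powdered K3PO4 (3 equiv), dioxane, CO (1 atm), rt → 50 °C; then H2O
Reagents that add atoms: carbon monoxide, [C-]#[O+]
Why: 9-BBN-H adds to the terminal alkene of 3 with boron on the CH2 terminus, so that C3 of the target becomes the only primary, and therefore the only transferable, B–C carbon of 5. Pd(0) then enters the benzylic C–Br bond of 2 by SN2-type oxidative addition, the benzylpalladium bromide (no β-hydrogen) inserts CO to give the arylacetylpalladium bromide 6 (C1–C2 bond), the phosphate-activated borate of 5 hands over its pentadecyl group, and reductive elimination from the acyl(alkyl)palladium forms the C2–C3 bond that joins the two large fragments. The closest known reaction type is the carbonylative Suzuki–Miyaura coupling of B-alkylboranes with aryl, alkenyl and benzyl halides under 1 atm of CO, run here in one flask with the hydroboration as a four-component assembly of alkene, borane, CO and benzyl halide. No ring is closed and no stereocentre is formed. CO insertion must precede transmetalation, which is secured by the fast, CO-sustained insertion at an sp3 benzyl–Pd bond set against the slow alkyl transfer from a borane activated only by suspended K3PO4 at 50 °C or below, and reductive elimination must outrun β-hydride loss from the pentadecyl group, which the electron-poor acyl ligand favours. The aryl benzyl ethers are inert to Pd(0) and mask phenols that 2 would otherwise O-benzylate, and the slight excess of 3 over 4 leaves no B–H to reduce the new ketone.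

**Step 3**
Reactants: 7 1-[3,5-bis(benzyloxy)phenyl]heptadecan-2-one
Product: 8 1-(3,5-dihydroxyphenyl)heptadecan-2-one (target)
Conditions: H2 (1 atm), 10 % Pd/C, EtOAc–EtOH 1:1, rt
Reagents that add atoms: none
Why: Catalytic hydrogenolysis should cleave both benzylic C–O bonds of the aryl benzyl ethers, while the C2 carbonyl, insulated from the ring by C1, behaves as an ordinary dialkyl ketone and is left alone by Pd/C at 1 atm.

**Compound list**
1 | 3,5-bis(benzyloxy)benzyl alcohol | OCc1cc(OCc2ccccc2)cc(OCc2ccccc2)c1 | starting material
2 | 3,5-bis(benzyloxy)benzyl bromide | BrCc1cc(OCc2ccccc2)cc(OCc2ccccc2)c1 | intermediate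
3 | 1-pentadecene | CCCCCCCCCCCCCC=C | starting material
4 | 9-borabicyclo[3.3.1]nonane (9-BBN-H, drawn as the monomer) | B1C2CCCC1CCC2 | starting material
5 | B-pentadecyl-9-BBN (9-pentadecyl-9-borabicyclo[3.3.1]nonane) | CCCCCCCCCCCCCCCB1C2CCCC1CCC2 | intermediate
6 | [3,5-bis(benzyloxy)phenyl]acetylpalladium(II) bromide (two PPh3 ligands omitted from the SMILES) | O=C(Cc1cc(OCc2ccccc2)cc(OCc2ccccc2)c1)[Pd]Br | intermediate
7 | 1-[3,5-bis(benzyloxy)phenyl]heptadecan-2-one | CCCCCCCCCCCCCCCC(=O)Cc1cc(OCc2ccccc2)cc(OCc2ccccc2)c1 | intermediate
8 | 1-(3,5-dihydroxyphenyl)heptadecan-2-one | CCCCCCCCCCCCCCCC(=O)Cc1cc(O)cc(O)c1 | target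

**Step count**
Total steps: 3. Longest linear sequence: 3 (1 → 2 → 7 → 8). The alkene branch enters in step 2 without a step of its own.

**Steps most likely to fail**

Step 2.
- What may go wrong: alkyl transfer to palladium before CO has inserted, hydrolytic capture of the acylpalladium species by adventitious water, or benzylation of the product enolate by bromide that has not yet reacted.
- Fallback: it sets out from 2 and returns at 7.
- Palladium-catalysed methoxycarbonylation of 2 (PdCl2(PPh3)2, CO 1 atm, MeOH, iPr2NEt, 50 °C) should give methyl [3,5-bis(benzyloxy)phenyl]acetate F1.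
- Me(MeO)NH·HCl and iPrMgCl in THF at −20 °C should convert this ester into 2-[3,5-bis(benzyloxy)phenyl]-N-methoxy-N-methylacetamide F2.
- Pentadecylmagnesium bromide F3, made from commercial 1-bromopentadecane and Mg in THF, should add once to F2 at 0 °C. The magnesium chelate holds until the aqueous HCl quench, which releases 7.
- The same C2–C3 bond then arises by a polar Weinreb ketone synthesis, with CO insertion and alkyl transfer carried out in separate flasks.

Step 3.
- What may go wrong: over-reduction of the carbonyl group, or stalling of the second debenzylation through catalyst poisoning by phosphine or boron residues and through poor solubility of the waxy substrate.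
- Fallback: it sets out from 5 and returns at 8, and it changes the helper group.
- Compound 5, made from 3 and 4 as in step 2, is coupled under the same CO conditions with commercial 3,5-dimethoxybenzyl bromide. This should give 1-(3,5-dimethoxyphenyl)heptadecan-2-one F4.
- The methyl ethers of F4 are then cleaved with BBr3 (CH2Cl2, −78 °C → rt, aqueous quench). This Lewis acid dealkylation needs neither a reducing agent nor a metal surface.

Step 1.
- What may go wrong: loss of the benzylic bromide by hydrolysis or self-alkylation of the electron-rich ring on silica while the phosphorus by-product is being removed.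
- Fallback: it sets out from 1 and returns at 7.
- SOCl2 (CH2Cl2, cat. DMF, 0 °C) should give 3,5-bis(benzyloxy)benzyl chloride F5, with only volatile co-products, so no chromatography is needed.
- This more robust electrophile replaces 2 in step 2. Benzyl chlorides are established partners in palladium carbonylations, and 60–70 °C with catalytic NaI should make up for the slower oxidative addition.

**Further compounds**
F1 | step 2 | methyl [3,5-bis(benzyloxy)phenyl]acetate | COC(=O)Cc1cc(OCc2ccccc2)cc(OCc2ccccc2)c1
F2 | step 2 | 2-[3,5-bis(benzyloxy)phenyl]-N-methoxy-N-methylacetamide | CON(C)C(=O)Cc1cc(OCc2ccccc2)cc(OCc2ccccc2)c1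
F3 | step 2 | pentadecylmagnesium bromide | CCCCCCCCCCCCCCC[Mg]Br
F4 | step 3 | 1-(3,5-dimethoxyphenyl)heptadecan-2-one | CCCCCCCCCCCCCCCC(=O)Cc1cc(OC)cc(OC)c1
F5 | step 1 | 3,5-bis(benzyloxy)benzyl chloride | ClCc1cc(OCc2ccccc2)cc(OCc2ccccc2)c1
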